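**Assumption:** The TRIP enantiomer is chosen to give the (12R) acetal in Step 5; the sense of induction is not predicted here, so it is to be established on the first run. Flavan numbering (O1, C2, C3, C4, C4a…C8a; chalcone ring primed) is used for the chroman unit. The target is the 2,4-trans flavan, (2R,4R).

## Retrosynthetic overview

1. The chalcone enone comes last, by Claisen–Schmidt condensation of a methyl ketone with benzaldehyde.
2. The C2–Ph bond is cut next: a phenyl nucleophile adds anti to a ring-A oxocarbenium released from a bridged diaryl acetal (2,8-dioxabicyclo[3.3.1]nonane), which sets C2 and the 2,4-trans relationship.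
3. The bridged acetal comes from enantioselective dearomatising C4-arylation of a chromenylium salt built on the chalcone ring, using C2v-symmetric 2,5-dimethoxyresorcinol as nucleophile (C4–C4a bond, sets C4), followed by acetalisation.
4. The chromenylium salt comes from 2,6-dihydroxy-4-methoxyacetophenone and a malonaldehyde acetal; the resorcinol comes from 4-methoxyphenol.
5. Ring order: benzopyrylium on the chalcone ring → bridged bicyclic acetal → flavan ring C, with the pyran oxygen transposed onto ring A.

## Route

**Step 1**
Reactants: 1, 4-methoxyphenol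
Product: 2, 2,6-dibromo-4-methoxyphenol
Conditions: Br2 (2.1 equiv), AcOH, NaOAc, 0 °C → rt
Reagents that add atoms: bromine, BrBr
Why: Electrophilic aromatic bromination, where the free OH directs to both ortho positions and the para position is blocked by OMe.

**Step 2**
Reactants: 2, 2,6-dibromo-4-methoxyphenol
Product: 3, 1,3-dibromo-2,5-dimethoxybenzene
Conditions: MeI, K2CO3, acetone, reflux
Reagents that add atoms: iodomethane, CI
Why: Williamson O-methylation of the acidic 2,6-dibromophenol.

**Step 3**
Reactants: 3, 1,3-dibromo-2,5-dimethoxybenzene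
Product: 4, 2,5-dimethoxybenzene-1,3-diol (C2v-symmetric)
Conditions: Pd2(dba)3 (2 mol %), t-BuXPhos (8 mol %), KOH (6 equiv), dioxane/H2O 1:1, 100 °C; then aq HCl
Reagents that add atoms: potassium hydroxide, [K+].[OH-]
Why: Twofold Pd-catalysed hydroxylation of aryl bromides (Buchwald-type C–O coupling with hydroxide), which leaves the methyl ethers untouched.

**Step 4**
Reactants: 5, 1-(2,6-dihydroxy-4-methoxyphenyl)ethan-1-one; 6, 1,1,3,3-tetramethoxypropane
Product: 7, 8-acetyl-7-hydroxy-5-methoxychromenylium tetrafluoroborate
Conditions: 6 (1.5 equiv), 48% aq HBF4 (3 equiv), AcOH, 50 °C; precipitate with Et2O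
Reagents that add atoms: tetrafluoroboric acid (counter-ion only), [H+].F[B-](F)(F)F
Why: Classical benzopyrylium synthesis from a phenol and a 1,3-dicarbonyl equivalent: Friedel–Crafts attack by one of the two equivalent ring CH positions on the unmasked malonaldehyde, closure by the adjacent OH and loss of MeOH/H2O give the aromatic cation, and the acyl-deactivated arene is slow to add to it a second time.

**Step 5 (key step)**
Reactants: 7, chromenylium salt (1.0 equiv); 4, 2,5-dimethoxybenzene-1,3-diol (1.5 equiv, excess recovered)
Product: 8, 1-[(6S,12R)-3,9-dihydroxy-1,4,11-trimethoxy-12H-6,12-methanodibenzo[d,g][1,3]dioxocin-8-yl]ethan-1-one. This is the bridged acetal: the CH bridgehead (future C4, R) carries both aryl rings, the acetal bridgehead (future C2, S) carries H and both aryl oxygens, and a CH2 links them.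
Conditions: TRIP (10 mol %, whichever enantiomer delivers the (12R) acetal), Na2CO3 (1.2 equiv), 4 Å MS, PhMe/CH2Cl2 4:1, −30 °C; filter, then TsOH·H2O (10 mol %), rt; recrystallise
Reagents that add atoms: none
Why: Proposed new method: the lipophilic chiral phosphate carries the insoluble chromenylium into solution as a contact ion pair (in equilibrium with its 7-oxo quinoidal base bound to the acid) while hydrogen-bonding an OH of 4, so one of the two equivalent CH positions of 4 attacks C4 on a single face (dearomatising the pyrylium and setting C4 = R); acid then adds the neighbouring OH of 4 across the enol ether, which can only bridge cis and so fixes the acetal carbon as S; the closest known reaction types are chiral-anion phase-transfer and phosphoric-acid-catalysed additions of phenols to flavylium salts giving 2,8-dioxabicyclo[3.3.1]nonanes, and phosphoric-acid-catalysed 1,6-additions of phenols to para-quinone methides.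

**Step 6**
Reactants: 8, bridged acetal; 9, phenylmagnesium bromide
Product: 10, 1-{2,6-dihydroxy-3-[(2R,4R)-7-hydroxy-5,8-dimethoxy-2-phenyl-3,4-dihydro-2H-chromen-4-yl]-4-methoxyphenyl}ethan-1-one
Conditions: (i) HMDS, cat. TMSCl, CH2Cl2, 40 °C, evaporate (transient bis-O-TMS ether, not isolated); (ii) Ph2CuMgBr [9 (5 equiv), CuBr·SMe2 (2.5 equiv)], BF3·OEt2 (2.5 equiv), THF/Et2O, −78 → −30 °C; (iii) 1 M HCl, MeOH, 0 °C
Reagents that add atoms: none (phenyl comes from 9; the TMS groups are lost on work-up)
Why: Proposed new method: BF3 ionises the acetal at the C2–O bond to the acetyl-conjugated aryloxy group (the less basic, better leaving oxygen), leaving the oxocarbenium on the electron-rich ring-A oxygen, and the non-chelating phenylcopper reagent attacks C2 anti to the departing oxygen and to the pseudo-axial C4 aryl group (inversion), giving C2 = R and the 2,4-trans flavan while leaving the hindered di-ortho-substituted ketone alone; the closest known reaction types are anti-selective BF3/organocopper cleavage of acetals and Lewis-acid C-arylation of bicyclic anhydro-sugar acetals.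

**Step 7**
Reactants: 10, flavan methyl ketone; 11, benzaldehyde
Product: 12, (E)-1-{2,6-dihydroxy-3-[(2R,4R)-7-hydroxy-5,8-dimethoxy-2-phenylchroman-4-yl]-4-methoxyphenyl}-3-phenylprop-2-en-1-one
Conditions: 11 (1.5 equiv), 50% aq KOH (20 equiv), EtOH, 0 °C → rt, Ar, 36 h; cold 1 M HCl to pH 5
Reagents that add atoms: none
Why: Claisen–Schmidt aldol condensation of the methyl-ketone enolate with a non-enolisable aldehyde gives the thermodynamic E-enone, the polyphenoxide form suppressing flavanone closure, and neither C2–H nor C4–H is acidic enough to epimerise.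

## Compound list

1 | 4-methoxyphenol | COc1ccc(O)cc1 | starting material
2 | 2,6-dibromo-4-methoxyphenol | COc1cc(Br)c(O)c(Br)c1 | intermediate
3 | 1,3-dibromo-2,5-dimethoxybenzene | COc1cc(Br)c(OC)c(Br)c1 | intermediate
4 | 2,5-dimethoxybenzene-1,3-diol | COc1cc(O)c(OC)c(O)c1 | intermediate
5 | 1-(2,6-dihydroxy-4-methoxyphenyl)ethan-1-one | COc1cc(O)c(C(C)=O)c(O)c1 | starting material
6 | 1,1,3,3-tetramethoxypropane | COC(OC)CC(OC)OC | starting material
7 | 8-acetyl-7-hydroxy-5-methoxychromenylium tetrafluoroborate | CC(=O)c1c(O)cc(OC)c2ccc[o+]c12.F[B-](F)(F)F | intermediate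
8 | 1-[(6S,12R)-3,9-dihydroxy-1,4,11-trimethoxy-12H-6,12-methanodibenzo[d,g][1,3]dioxocin-8-yl]ethan-1-one | CC(=O)c1c(O)cc(OC)c2c1O[C@@H]1C[C@H]2c2c(OC)cc(O)c(OC)c2O1 | intermediate
9 | phenylmagnesium bromide | Br[Mg]c1ccccc1 | starting material
10 | 1-{2,6-dihydroxy-3-[(2R,4R)-7-hydroxy-5,8-dimethoxy-2-phenylchroman-4-yl]-4-methoxyphenyl}ethan-1-one | COc1cc(O)c(C(C)=O)c(O)c1[C@H]1C[C@H](c2ccccc2)Oc2c(OC)c(O)cc(OC)c21 | intermediate
11 | benzaldehyde | O=Cc1ccccc1 | starting material
12 | (E)-1-{2,6-dihydroxy-3-[(2R,4R)-7-hydroxy-5,8-dimethoxy-2-phenylchroman-4-yl]-4-methoxyphenyl}-3-phenylprop-2-en-1-one | COc1cc(O)c(C(=O)/C=C/c2ccccc2)c(O)c1[C@H]1C[C@H](c2ccccc2)Oc2c(OC)c(O)cc(OC)c21 | target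

## Summary

Total steps: 7. Longest linear sequence: 6 (1 → 2 → 3 → 4 → 8 → 10 → 12); Step 4 is a one-step side branch.

Steps most likely to fail:

1. **Step 6** (wrong acetal C–O bond cleaved, or poor diastereoselectivity). Fallback: reverse the order of the C2 and C4 events. Make the ring-A chromenylium from 4 and 6, add a phenylboronate enantioselectively at C2 (chiral diol/Lewis acid) to give the (R)-flav-3-ene, then carry out acid-mediated hydroarylation with 5, where the aryl group adds trans to the 2-phenyl group.
2. **Step 5** (low ee, or C2 rather than C4 attack). Fallback: switch from ion-pair to covalent iminium catalysis. Open 7 with aqueous NaHCO3 to the (E)-2-hydroxycinnamaldehyde and run a diarylprolinol silyl ether-catalysed Friedel–Crafts addition of 4, then acid acetalisation to the same acetal 8.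
3. **Step 4** (double addition of 5 to the cation, or aldol at the acetyl group). Fallback: build the three-carbon unit stepwise. Vilsmeier formylation of 5 at C3, Wittig homologation with Ph3P=CHCHO to the (E)-2-hydroxycinnamaldehyde, then HBF4 cyclodehydration to 7 (or direct use of the aldehyde in the iminium variant above).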